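## The problem

The target is a cyclohexene, numbered here C1 (quaternary), C2, C3, C4(CH3)=C5, C6, that carries two 5,7-dimethoxycoumarins through their C8 positions. Ring B sits directly on C6; ring A is joined to C1 through a Z-ethenyl bridge Ca=Cb (Cb on C1), and C1 also bears CH3. There are only two stereocentres, C1 and C6, but they are adjacent and one is quaternary. CH3 on C1 is trans to the aryl group on C6, so Cb is cis to it. Once C6 is fixed it can direct C1, because an enolisable carbon next to a fixed tertiary centre is alkylated anti to that centre's substituent; the reverse relay is much harder. The aryl–C6 bond lies between two ortho oxygens of ring B, which speaks against making it by a late coupling and for carrying the arene from the start. Several groups are fragile: the Z-styrene (less stable isomer, sensitive to acid, iodine and light), the two lactones (opened by hydroxide, alkoxide, hydride and organometallics, with photoreactive C3=C4 bonds), and the C6–H bond, which is both benzylic and allylic. The enabling feature is that ArB–C6–C1–Cb, read with the ring-B oxygen on C8a, is a 3,4-dihydrocoumarin in which C6 is C4, C1 is C3 and Cb is the lactone carbonyl. Both stereocentres can therefore be set on a flat third coumarin.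

## Retrosynthesis

**Z-alkene.** The Ca=Cb double bond of target 23 is taken back to the triple bond of alkyne 22. An alkyne cannot isomerise during earlier steps, and syn delivery of hydrogen gives the Z geometry by mechanism. An olefination of a C1 aldehyde with a coumarinylmethyl ylide would depend on the poor Z/E control of semistabilised ylides. The forward step must add one equivalent of hydrogen to a hindered alkyne and spare the ring alkene and both coumarin C3=C4 bonds.

**Ca–C8 bond of ring A.** Alkyne 22 is cut into terminal alkyne 19 and iodide 21 (Sonogashira). Ring A then arrives complete, flat and achiral, one step from commercial coumarin 20. The neighbouring cut, C8 of ring B to C6, would need an sp2–sp3 coupling at a secondary allylic stereocentre between two ortho oxygens. The forward step must couple at an iodide flanked by OCH3 and the ring oxygen without opening either lactone.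

**Pyranone of ring B.** Coumarin 19 is cut at C3=C4 and O1–C2 back to salicylaldehyde 16, and 16 at its formyl carbon back to phenol 15. Ring B is thus carried through the organometallic steps as a plain dimethoxyphenol, which a finished coumarin would not survive. Phenol 15 has a single free ortho position, so the site of formylation is fixed by structure.

**Alkyne and phenol from one lactone.** In 15 the phenol oxygen and the ethynyl group are cis on C6 and C1. Joining them through Cb gives lactol 14 and then lactone 13. Forward, hydride reduction stops at the lactol and a one-carbon homologation (Ohira–Bestmann) adds Ca. This cut replaces two remote functional groups by one ring and reveals the third coumarin. The reduction must stop at the lactol.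

**Cyclohexene.** The C4=C5 bond of 13 is cut by ring-closing metathesis to diene 12, a dihydrocoumarin with a vinyl group on C4 and a 3-methylbut-3-enyl chain on C3. No stereocentre is involved in the closure. It only requires the two arms to be cis, which is also what makes the lactone cis-fused.

**Key disconnection.** Diene 12 is cut at C4–vinyl (C5–C6 of the target) and at C3–CH3 (C1–CH3), back to flat coumarin 7, vinyl Grignard reagent 8 and iodomethane 9. The order is dictated by stereochemistry. The group added last to the enolate ends trans to vinyl, so CH3 must come last and the butenyl chain must already be on C3. Two C–C bonds and both stereocentres are removed, and the precursor is achiral. The forward step must achieve enantioface-selective 1,4-addition to a crowded, electron-rich acceptor and anti alkylation to a quaternary carbon.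

**Template coumarin.** Coumarin 7 is cut at O1–C2 to E-cinnamate 5 (light-driven E to Z isomerisation and lactonisation forward). Ester 5 is cut at its C=C bond to phosphonate 3 and aldehyde 4, and 3 at its α-carbon to phosphonoacetate 1 and bromide 2. All four starting materials are commercial.

**Iodide.** Iodide 21 is cut at C–I to coumarin 20.

## Roads not taken

**Alternative 1:** The cut removes the benzene ring of coumarin B and leaves C6 carrying a silyloxyethynyl group. The precursor is siloxyalkyne A2, a cyclohexene that already holds both stereocentres, with a silyloxymethyl group standing in for Cb. Forward, A2 would be heated with 3-methoxycyclobut-2-en-1-one A3. Four-electron ring opening of A3, [2+2] addition to the alkyne, a second four-electron opening and a six-electron closure build the arene on C6 and give phenol A1, whose three ring oxygens are already told apart.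

- Merits: the crowded aryl–C6 bond is never made by coupling, the benzannulation is a known thermal reaction that needs no catalyst, and the oxygen pattern of A1 fixes the later pyranone regiochemistry as firmly as the chosen plan does.
- Weak points: the annulation sets neither stereocentre. The vicinal quaternary/tertiary pair must be made first on a cyclohexene with no arene to help, and an ynol ether must then be built on hindered C6, so the hard problem only moves upstream. After A1, methylation, two desilylations, oxidation and alkynylation are needed before the sequence meets the chosen route at 15, about four operations more, on top of a longer approach to A2.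
- Comparison: in precedent for the key step this road is the stronger one. The chosen plan sets against it that its one unprecedented step creates both stereocentres from an achiral precursor made in three steps, and that a known detour to the same product 12 exists.

**Alternative 2:** Three bonds are cut at once, C8(ring B)–C6, C6–C1 and O–Cb, which reduces the core to 3,5-dimethoxyphenol A5 and the acyclic (2Z)-dienal A6 carrying a methyl enol ether. Forward, an ammonium carboxylate would condense the ortho carbon of A5 with the aldehyde of A6 to the vinyl o-quinone methide A7. The tethered enol ether would then add across the O=C–C=C unit of A7 in an inverse-demand hetero-Diels–Alder reaction under a chiral phosphoric acid, giving methyl acetal A4 with the cyclohexene, a temporary pyran and both stereocentres.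

- Merits: this is the shortest and most convergent road. A4 is at the oxidation level of lactol 14, so hydrolysis would enter the chosen route at step 7 and save four or five steps.
- Weak points: three selectivities rest on one event. A7 is a 1-oxatriene whose usual fate is oxa-6π electrocyclisation, which competes directly with the cycloaddition. The carbocycle can only close if the C4=C5 bond of A6 is Z, a geometry an amine catalyst can scramble through dienamine formation. Control of absolute configuration by a phosphoric acid in an ammonium-buffered medium would have to outrun the uncatalysed reaction of a very reactive intermediate.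
- Comparison: the chosen plan is longer, and that is conceded. It sets against this that each selectivity has its own understood source (ligand for the face, the C4 substituent for the alkylation, the cis arms for the ring fusion) and that its key step has a fallback made only of known reactions.

**Alternative 3:** The cyclohexene is cut at C1–C2 and C5–C6, a Diels–Alder reaction on the C3=C4 bond of a coumarin; this is the same template idea with a different bond set. Forward, 5,7-dimethoxy-2-oxo-2H-chromene-3-carbaldehyde A9 and (E)-trimethyl(2-methylbuta-1,3-dienyl)silane A10 would combine under a chiral Lewis acid chelated by the 1,3-dicarbonyl unit to give the cis-fused adduct A8.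

- Merits, in several respects equal or better: 3-acylcoumarins are established dienophiles, two-point binding to a Lewis acid is a proven way to control the face, suprafacial addition guarantees the cis fusion, both stereocentres and the carbocycle form in one step, and no organometallic reagent comes near the lactone.
- Weak points: the quaternary carbon of A8 carries CHO where CH3 is needed, and the ring alkene lies between C3 and C4 of the target numbering. The formyl group must be deoxygenated beside the lactone and the allylsilane protodesilylated with allylic transposition, three or four operations where the chosen plan needs one metathesis. The donor methoxy groups lower the dienophilicity, the silyl-bearing diene terminus must bond to C4 next to the peri methoxy group, and the regiochemistry depends on the 2-methyl group outweighing the silyl group.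
- Comparison: the chosen plan installs CH3 directly at the right oxidation level and needs no activating group that must later be removed. It pays with a less well precedented C–C bond formation at C4.

Key step: step 4

Assumption: electrophilic iodination of 5,7-dimethoxycoumarin 20 is taken to occur at C8 (ortho to OCH3 on C7 and to the ring oxygen, para to OCH3 on C5) and not at C6 or C3; the site would be confirmed by NOE on 21 before use.

Assumption: which antipode of the ferrocenyl bisphosphine gives the 4S product cannot be derived from the structure; it would be fixed in a first trial, both antipodes being commercial.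

## Route

Step 1
Reactants: 1 triethyl phosphonoacetate; 2 bromide 4-bromo-2-methylbut-1-ene
Product: 3 ethyl 2-(diethoxyphosphoryl)-5-methylhex-5-enoate (racemic)
Conditions: NaH, DMF, 0 °C; then 2, NaI (cat.), 60 °C
Reagents that add atoms: none
Why: Alkylation of the sodium salt of a phosphonoacetate with a primary bromide under iodide catalysis is routine; a small excess of 2 offsets loss by elimination, and the hindered, less acidic product resists a second alkylation.

Step 2
Reactants: 3 ethyl 2-(diethoxyphosphoryl)-5-methylhex-5-enoate; 4 salicylaldehyde 2-hydroxy-4,6-dimethoxybenzaldehyde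
Product: 5 ethyl (2E)-2-[(2-hydroxy-4,6-dimethoxyphenyl)methylidene]-5-methylhex-5-enoate
Conditions: NaH (2.2 equiv), THF, 0 °C → reflux
Reagents that add atoms: none
Why: Horner–Wadsworth–Emmons olefination, with the second equivalent of base holding the phenol as its phenoxide; the α-branched phosphonate should give mainly the E-ester (aryl trans to the ester group), and any Z-ester lactonises to 7 and is carried forward with 5.

Step 3
Reactants: 5 ethyl (2E)-2-[(2-hydroxy-4,6-dimethoxyphenyl)methylidene]-5-methylhex-5-enoate
Product: 7 alkylcoumarin 5,7-dimethoxy-3-(3-methylbut-3-en-1-yl)-2H-chromen-2-one, via Z-cinnamate ester 6 (not isolated)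
Conditions: hν (365 nm), MeCN (dilute), rt
Reagents that add atoms: none
Why: Irradiation of α-alkyl-o-hydroxycinnamates drives E to Z isomerisation, and the Z-ester 6, with phenol and ester now cis, lactonises with loss of ethanol; dilution suppresses [2+2] dimerisation of the weakly absorbing product, and the isolated 1,1-disubstituted alkene is transparent.

Step 4
Reactants: 7 alkylcoumarin 5,7-dimethoxy-3-(3-methylbut-3-en-1-yl)-2H-chromen-2-one; 8 vinylmagnesium bromide; 9 iodomethane
Product: 12 (3S,4S)-4-ethenyl-5,7-dimethoxy-3-methyl-3-(3-methylbut-3-en-1-yl)-3,4-dihydro-2H-chromen-2-one, via silyl ketene acetal 10 (not isolated), via lithium enolate 11 (not isolated)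
Conditions: CuBr·SMe2 (5 mol%), (R)-1-[(Sp)-2-(diphenylphosphino)ferrocenyl]ethyldicyclohexylphosphine (6 mol%), Me3SiCl, t-BuOMe, −78 °C, slow addition of 8; then MeLi, −78 → −30 °C; then 9, DMPU, −78 → 0 °C
Reagents that add atoms: vinylmagnesium bromide 8, C=C[Mg]Br; iodomethane 9, CI
Why: Proposed new method: a vinyl species of monovalent copper bound to the chiral ferrocenyl bisphosphine forms a π-complex with the C3=C4 bond of 7, whose carbonyl oxygen is activated by Me3SiCl, and oxidative addition followed by reductive elimination delivers vinyl to C4 and leaves silyl ketene acetal 10; MeLi then cleaves the O–Si bond to give lithium enolate 11, which iodomethane alkylates at C3. The closest known reaction type is the copper/ferrocenyl-bisphosphine-catalysed conjugate addition of alkyl Grignard reagents to 3-unsubstituted coumarins with trapping of the enolate, together with the silyl-Lewis-acid-assisted form of such additions to weak acceptors; new here are the vinyl nucleophile, the 3-alkyl group and the peri methoxy group. The silyl chloride is added because the two methoxy groups push electron density into C4 and the α-substituent slows the addition, and it also stores the adduct in a form that cannot expel the phenoxide as a ketene. No ring closes. C4 (the future C6) is set by the ligand, which selects one face of the flat lactone. C3 (the future C1) is set by the substrate: the peri methoxy group and the C3 chain force the C4 vinyl group pseudoaxial, so iodomethane enters the enolate from the opposite face, placing CH3 trans and the butenyl chain cis to vinyl. The step needs 1,4- over 1,2-addition, which low temperature, slow addition of 8 and the silyl chloride should secure, and C- over O-methylation, which the lithium counter-ion and the soft electrophile favour.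

Step 5
Reactants: 12 (3S,4S)-4-ethenyl-5,7-dimethoxy-3-methyl-3-(3-methylbut-3-en-1-yl)-3,4-dihydro-2H-chromen-2-one
Product: 13 (6aS,10aS)-1,3-dimethoxy-6a,9-dimethyl-6a,7,8,10a-tetrahydro-6H-benzo[c]chromen-6-one (cis-fused)
Conditions: second-generation Grubbs catalyst (H2IMes)(PCy3)Cl2Ru=CHPh (5 mol%), CH2Cl2, 40 °C
Reagents that add atoms: none
Why: Ring-closing metathesis of the cis-disposed vinyl and 3-methylbut-3-enyl arms closes the six-membered ring with its trisubstituted C4=C5 bond and releases ethene; neither stereocentre is touched, and the cis arms allow only the cis-fused bicycle.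

Step 6
Reactants: 13 (6aS,10aS)-1,3-dimethoxy-6a,9-dimethyl-6a,7,8,10a-tetrahydro-6H-benzo[c]chromen-6-one
Product: 14 (6aS,10aS)-1,3-dimethoxy-6a,9-dimethyl-6a,7,8,10a-tetrahydro-6H-benzo[c]chromen-6-ol (both C6 epimers)
Conditions: i-Bu2AlH (1.1 equiv), CH2Cl2, −78 °C; aqueous potassium sodium tartrate
Reagents that add atoms: none
Why: Partial reduction of a 3,4-dihydrocoumarin to the 2-chromanol is well known; the tetrahedral aluminate persists at −78 °C and the quaternary α-carbon hinders a second hydride delivery.

Step 7
Reactants: 14 (6aS,10aS)-1,3-dimethoxy-6a,9-dimethyl-6a,7,8,10a-tetrahydro-6H-benzo[c]chromen-6-ol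
Product: 15 phenol 2-[(1R,6S)-6-ethynyl-3,6-dimethylcyclohex-2-en-1-yl]-3,5-dimethoxyphenol
Conditions: dimethyl (1-diazo-2-oxopropyl)phosphonate, K2CO3, MeOH, 0 °C → rt
Reagents that add atoms: dimethyl (1-diazo-2-oxopropyl)phosphonate, COP(=O)(OC)C(=[N+]=[N-])C(C)=O
Why: Ohira–Bestmann homologation: in basic methanol the lactol is in equilibrium with the phenoxide aldehyde, which is trapped by the diazomethylphosphonate anion formed in the flask, and loss of N2 with 1,2-hydrogen shift gives the alkyne; the aldehyde has no α-hydrogen, so C1 cannot epimerise.

Step 8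
Reactants: 15 phenol 2-[(1R,6S)-6-ethynyl-3,6-dimethylcyclohex-2-en-1-yl]-3,5-dimethoxyphenol
Product: 16 salicylaldehyde 3-[(1R,6S)-6-ethynyl-3,6-dimethylcyclohex-2-en-1-yl]-2-hydroxy-4,6-dimethoxybenzaldehyde
Conditions: MgCl2, Et3N, (CH2O)n, MeCN, reflux
Reagents that add atoms: paraformaldehyde (as formaldehyde), C=O
Why: Magnesium-mediated ortho-formylation (Casnati–Skattebøl): the magnesium phenoxide delivers formaldehyde to the only free ortho position and a second formaldehyde oxidises the benzylic alkoxide; the position between the two methoxy groups is not ortho to the oxygen–magnesium bond and is not reached.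

Step 9
Reactants: 16 salicylaldehyde 3-[(1R,6S)-6-ethynyl-3,6-dimethylcyclohex-2-en-1-yl]-2-hydroxy-4,6-dimethoxybenzaldehyde
Product: 19 coumarin 8-[(1R,6S)-6-ethynyl-3,6-dimethylcyclohex-2-en-1-yl]-5,7-dimethoxy-2H-chromen-2-one, via E-cinnamate ester 17 (not isolated), via Z-cinnamate ester 18 (not isolated)
Conditions: Ph3P=CHCO2Et, PhNEt2, reflux
Reagents that add atoms: ethyl (triphenylphosphoranylidene)acetate, CCOC(=O)C=P(c1ccccc1)(c1ccccc1)c1ccccc1
Why: Wittig olefination of the salicylaldehyde with the stabilised ylide, followed in the hot amine by E to Z equilibration and lactonisation with loss of ethanol, is the standard route to 5,7-dialkoxycoumarins; the isolated alkyne and ring alkene have no thermal pathway open at this temperature.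

Step 10
Reactants: 20 coumarin 5,7-dimethoxy-2H-chromen-2-one
Product: 21 iodide 8-iodo-5,7-dimethoxy-2H-chromen-2-one
Conditions: N-iodosuccinimide, CF3CO2H (cat.), MeCN, rt
Reagents that add atoms: N-iodosuccinimide, O=C1CCC(=O)N1I
Why: Electrophilic aromatic iodination; C8 is activated by three oxygen substituents and is less crowded than C6 between the two methoxy groups.

Step 11
Reactants: 19 coumarin 8-[(1R,6S)-6-ethynyl-3,6-dimethylcyclohex-2-en-1-yl]-5,7-dimethoxy-2H-chromen-2-one; 21 iodide 8-iodo-5,7-dimethoxy-2H-chromen-2-one
Product: 22 alkyne 8-[(1R,6S)-6-[(5,7-dimethoxy-2-oxo-2H-chromen-8-yl)ethynyl]-3,6-dimethylcyclohex-2-en-1-yl]-5,7-dimethoxy-2H-chromen-2-one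
Conditions: Pd(PPh3)2Cl2 (5 mol%), CuI (10 mol%), Et3N, DMF, 60 °C, degassed
Reagents that add atoms: none
Why: Sonogashira coupling: oxidative addition of zerovalent palladium into the aryl–iodine bond, transmetalation from the copper acetylide and reductive elimination; a tertiary amine is used so that neither lactone is opened.

Step 12
Reactants: 22 alkyne 8-[(1R,6S)-6-[(5,7-dimethoxy-2-oxo-2H-chromen-8-yl)ethynyl]-3,6-dimethylcyclohex-2-en-1-yl]-5,7-dimethoxy-2H-chromen-2-one
Product: 23 8-[(1R,6R)-6-[(Z)-2-(5,7-dimethoxy-2-oxo-2H-chromen-8-yl)ethenyl]-3,6-dimethylcyclohex-2-en-1-yl]-5,7-dimethoxy-2H-chromen-2-one (target)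
Conditions: H2 (1 atm), Pd/CaCO3 poisoned with Pb(OAc)2, quinoline, EtOAc, rt, stopped at one equivalent
Reagents that add atoms: none
Why: Syn addition of one equivalent of hydrogen on the poisoned palladium surface gives the Z-alkene; the trisubstituted ring alkene and the conjugated coumarin C3=C4 bonds are not reduced on this catalyst.

## Compound list

1 | triethyl phosphonoacetate | CCOC(=O)CP(=O)(OCC)OCC | starting material
2 | 4-bromo-2-methylbut-1-ene | C=C(C)CCBr | starting material
3 | ethyl 2-(diethoxyphosphoryl)-5-methylhex-5-enoate (racemic) | CCOC(=O)C(CCC(C)=C)P(=O)(OCC)OCC | intermediate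
4 | 2-hydroxy-4,6-dimethoxybenzaldehyde | COc1cc(O)c(C=O)c(OC)c1 | starting material
5 | ethyl (2E)-2-[(2-hydroxy-4,6-dimethoxyphenyl)methylidene]-5-methylhex-5-enoate | CCOC(=O)/C(CCC(C)=C)=C/c1c(O)cc(OC)cc1OC | intermediate
6 | ethyl (2Z)-2-[(2-hydroxy-4,6-dimethoxyphenyl)methylidene]-5-methylhex-5-enoate | CCOC(=O)/C(CCC(C)=C)=C\c1c(O)cc(OC)cc1OC | intermediate (not isolated)
7 | 5,7-dimethoxy-3-(3-methylbut-3-en-1-yl)-2H-chromen-2-one | COc1cc(OC)c2cc(CCC(C)=C)c(=O)oc2c1 | intermediate
8 | vinylmagnesium bromide | C=C[Mg]Br | starting material
9 | iodomethane | CI | starting material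
10 | {[(4S)-4-ethenyl-5,7-dimethoxy-3-(3-methylbut-3-en-1-yl)-4H-chromen-2-yl]oxy}(trimethyl)silane | C=C[C@H]1c2c(OC)cc(OC)cc2OC(O[Si](C)(C)C)=C1CCC(C)=C | intermediate (not isolated)
11 | lithium (4S)-4-ethenyl-5,7-dimethoxy-3-(3-methylbut-3-en-1-yl)-4H-chromen-2-olate | C=C[C@H]1c2c(OC)cc(OC)cc2OC(O[Li])=C1CCC(C)=C | intermediate (not isolated)
12 | (3S,4S)-4-ethenyl-5,7-dimethoxy-3-methyl-3-(3-methylbut-3-en-1-yl)-3,4-dihydro-2H-chromen-2-one (vinyl trans to CH3) | C=C[C@H]1c2c(OC)cc(OC)cc2OC(=O)[C@@]1(C)CCC(C)=C | intermediate
13 | (6aS,10aS)-1,3-dimethoxy-6a,9-dimethyl-6a,7,8,10a-tetrahydro-6H-benzo[c]chromen-6-one (cis-fused) | CC1=C[C@H]2c3c(OC)cc(OC)cc3OC(=O)[C@@]2(C)CC1 | intermediate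
14 | (6aS,10aS)-1,3-dimethoxy-6a,9-dimethyl-6a,7,8,10a-tetrahydro-6H-benzo[c]chromen-6-ol (both C6 epimers) | CC1=C[C@H]2c3c(OC)cc(OC)cc3OC(O)[C@@]2(C)CC1 | intermediate
15 | 2-[(1R,6S)-6-ethynyl-3,6-dimethylcyclohex-2-en-1-yl]-3,5-dimethoxyphenol | C#C[C@@]1(C)CCC(C)=C[C@H]1c1c(O)cc(OC)cc1OC | intermediate
16 | 3-[(1R,6S)-6-ethynyl-3,6-dimethylcyclohex-2-en-1-yl]-2-hydroxy-4,6-dimethoxybenzaldehyde | C#C[C@@]1(C)CCC(C)=C[C@H]1c1c(O)c(C=O)c(OC)cc1OC | intermediate
17 | ethyl (2E)-3-{3-[(1R,6S)-6-ethynyl-3,6-dimethylcyclohex-2-en-1-yl]-2-hydroxy-4,6-dimethoxyphenyl}prop-2-enoate | C#C[C@@]1(C)CCC(C)=C[C@H]1c1c(O)c(/C=C/C(=O)OCC)c(OC)cc1OC | intermediate (not isolated)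
18 | ethyl (2Z)-3-{3-[(1R,6S)-6-ethynyl-3,6-dimethylcyclohex-2-en-1-yl]-2-hydroxy-4,6-dimethoxyphenyl}prop-2-enoate | C#C[C@@]1(C)CCC(C)=C[C@H]1c1c(O)c(/C=C\C(=O)OCC)c(OC)cc1OC | intermediate (not isolated)
19 | 8-[(1R,6S)-6-ethynyl-3,6-dimethylcyclohex-2-en-1-yl]-5,7-dimethoxy-2H-chromen-2-one | C#C[C@@]1(C)CCC(C)=C[C@H]1c1c(OC)cc(OC)c2ccc(=O)oc12 | intermediate
20 | 5,7-dimethoxy-2H-chromen-2-one | COc1cc(OC)c2ccc(=O)oc2c1 | starting material
21 | 8-iodo-5,7-dimethoxy-2H-chromen-2-one | COc1cc(OC)c2ccc(=O)oc2c1I | intermediate
22 | 8-[(1R,6S)-6-[(5,7-dimethoxy-2-oxo-2H-chromen-8-yl)ethynyl]-3,6-dimethylcyclohex-2-en-1-yl]-5,7-dimethoxy-2H-chromen-2-one | COc1cc(OC)c2ccc(=O)oc2c1C#C[C@@]1(C)CCC(C)=C[C@H]1c1c(OC)cc(OC)c2ccc(=O)oc12 | intermediate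
23 | 8-[(1R,6R)-6-[(Z)-2-(5,7-dimethoxy-2-oxo-2H-chromen-8-yl)ethenyl]-3,6-dimethylcyclohex-2-en-1-yl]-5,7-dimethoxy-2H-chromen-2-one | COc1cc(OC)c2ccc(=O)oc2c1/C=C\[C@@]1(C)CCC(C)=C[C@H]1c1c(OC)cc(OC)c2ccc(=O)oc12 | target

The descriptor of the quaternary carbon changes from S (15 to 22) to R (23) only because the alkenyl group ranks below the ring carbon where the alkynyl group ranked above it; the arrangement in space is unchanged.

## Step count and least certain steps

Total: 12 steps. Longest linear sequence: 11 steps (steps 1 to 9, 11 and 12); step 10 is a one-step branch.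

**Step 4 (key step).**
- What may go wrong: the conjugate addition may be slow or fail, because the 5- and 7-methoxy groups make C4 electron-rich and the C3 chain and the peri methoxy group crowd it. Raising the temperature to compensate invites 1,2-addition at the lactone carbonyl. Face selectivity may be poor, since vinyl Grignard reagents are weak partners in this catalysis and are delivered in THF, which loosens ligand control. Unmasking of the silyl ketene acetal may be incomplete, or the enolate may be O-methylated.
- Fallback (known reactions only; sets out from aldehyde 4, returns at 12):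
  - The phenol of 4 is protected (MeOCH2Cl, i-Pr2NEt) to give 2-(methoxymethoxy)-4,6-dimethoxybenzaldehyde F1.
  - Knoevenagel–Doebner condensation with malonic acid (pyridine, piperidine, 90 °C) gives (2E)-3-[2-(methoxymethoxy)-4,6-dimethoxyphenyl]prop-2-enoic acid F2.
  - Coupling to (4R)-4-phenyl-1,3-oxazolidin-2-one (t-BuCOCl, Et3N, LiCl, THF) gives the N-enoyl imide F3.
  - Copper-mediated addition of 8 (CuBr·SMe2, THF, −40 → −10 °C) to the chelated s-cis imide, anti to the phenyl group of the auxiliary, gives the (3S)-pent-4-enoyl imide F4.
  - Aqueous HCl in THF removes the acetal; the freed phenol closes onto the imide carbonyl and expels the auxiliary, giving (4S)-4-ethenyl-5,7-dimethoxy-3,4-dihydro-2H-chromen-2-one F5.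
  - Enolisation (LiN(i-Pr)2, THF, −78 °C) and alkylation with bromide 2 (DMPU), anti to vinyl, gives the trans-3-(3-methylbut-3-enyl) lactone F6.
  - A second enolisation and methylation with 9, again anti to vinyl, gives 12.
  - Cost: seven operations replace steps 1 to 4, and the auxiliary is stoichiometric.

**Step 2.**
- What may go wrong: olefination may stall, because the phenoxide formed under the reaction conditions donates into the aldehyde, which is also flanked by two ortho substituents, while the phosphonate is α-branched.
- Fallback (sets out from 3 and 4, returns at 7): saponification of the carboxylic ester of 3 (NaOH, EtOH/H2O; phosphonate esters survive) gives 2-(diethoxyphosphoryl)-5-methylhex-5-enoic acid F7. Carbodiimide esterification with the phenol of 4 gives the aryl phosphonoacetate F8. LiCl and DBU in MeCN then effect an intramolecular Horner–Wadsworth–Emmons reaction in which only the lactone-forming geometry is possible, so 7 forms directly and step 3 is not needed.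

**Step 10.**
- What may go wrong: iodination may occur at C6 or at C3 in competition with C8, since all three positions are activated.
- Fallback (sets out from aldehyde 4, returns at 21): iodination of 4 as its phenoxide (I2, aqueous NaHCO3), directed ortho to the hydroxyl group, gives 2-hydroxy-3-iodo-4,6-dimethoxybenzaldehyde F9; its substitution pattern is read from the NOE contacts of the one remaining aromatic hydrogen. The olefination–lactonisation of step 9 applied to F9 then builds the pyranone, which places the iodine at C8 of 21 by construction.

**Step 12.**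
- What may go wrong: hydrogen uptake may stall at the alkyne, which has a quaternary carbon on one side and a di-ortho-substituted arene on the other. Forcing it invites over-reduction or Z to E isomerisation on the catalyst.
- Fallback (sets out from alkyne 19 and iodide 21, returns at 23, and so also replaces step 11): rhodium-catalysed trans-hydroboration of 19 with pinacolborane ([Rh(cod)Cl]2, P(i-Pr)3, Et3N, cyclohexane, rt) sets the Z geometry on the small terminal alkyne and gives the Z-alkenylboronate F10. Suzuki–Miyaura coupling of F10 with 21 (Pd(OAc)2, SPhos, K3PO4, THF/H2O, 40 °C) then joins Ca to C8 of ring A with retention of geometry.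

## Further compounds

F1 | step 4 | 2-(methoxymethoxy)-4,6-dimethoxybenzaldehyde | COCOc1cc(OC)cc(OC)c1C=O
F2 | step 4 | (2E)-3-[2-(methoxymethoxy)-4,6-dimethoxyphenyl]prop-2-enoic acid | COCOc1cc(OC)cc(OC)c1/C=C/C(=O)O
F3 | step 4 | (4R)-3-{(2E)-3-[2-(methoxymethoxy)-4,6-dimethoxyphenyl]prop-2-enoyl}-4-phenyl-1,3-oxazolidin-2-one | COCOc1cc(OC)cc(OC)c1/C=C/C(=O)N1C(=O)OC[C@H]1c1ccccc1
F4 | step 4 | (4R)-3-{(3S)-3-[2-(methoxymethoxy)-4,6-dimethoxyphenyl]pent-4-enoyl}-4-phenyl-1,3-oxazolidin-2-one | C=C[C@H](CC(=O)N1C(=O)OC[C@H]1c1ccccc1)c1c(OCOC)cc(OC)cc1OC
F5 | step 4 | (4S)-4-ethenyl-5,7-dimethoxy-3,4-dihydro-2H-chromen-2-one | C=C[C@H]1c2c(OC)cc(OC)cc2OC(=O)C1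
F6 | step 4 | (3R,4R)-4-ethenyl-5,7-dimethoxy-3-(3-methylbut-3-en-1-yl)-3,4-dihydro-2H-chromen-2-one (butenyl trans to vinyl) | C=C[C@H]1c2c(OC)cc(OC)cc2OC(=O)[C@@H]1CCC(C)=C
F7 | step 2 | 2-(diethoxyphosphoryl)-5-methylhex-5-enoic acid (racemic) | OC(=O)C(CCC(C)=C)P(=O)(OCC)OCC
F8 | step 2 | 2-formyl-3,5-dimethoxyphenyl 2-(diethoxyphosphoryl)-5-methylhex-5-enoate (racemic) | CCOP(=O)(OCC)C(CCC(C)=C)C(=O)Oc1cc(OC)cc(OC)c1C=O
F9 | step 10 | 2-hydroxy-3-iodo-4,6-dimethoxybenzaldehyde | O=Cc1c(O)c(I)c(OC)cc1OC
F10 | step 12 | 8-[(1R,6R)-3,6-dimethyl-6-[(Z)-2-(4,4,5,5-tetramethyl-1,3,2-dioxaborolan-2-yl)ethenyl]cyclohex-2-en-1-yl]-5,7-dimethoxy-2H-chromen-2-one | CC1(C)OB(/C=C\[C@@]2(C)CCC(C)=C[C@H]2c2c(OC)cc(OC)c3ccc(=O)oc23)OC1(C)C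
A1 | alternative 1 | 2-[(1R,6S)-6-({[tert-butyl(dimethyl)silyl]oxy}methyl)-3,6-dimethylcyclohex-2-en-1-yl]-5-methoxy-3-{[tri(propan-2-yl)silyl]oxy}phenol | CC(C)(C)[Si](C)(C)OC[C@@]1(C)CCC(C)=C[C@H]1c1c(O)cc(OC)cc1O[Si](C(C)C)(C(C)C)C(C)C
A2 | alternative 1 | tert-butyl{[(1S,2R)-1,4-dimethyl-2-({[tri(propan-2-yl)silyl]oxy}ethynyl)cyclohex-3-en-1-yl]methoxy}dimethylsilane | CC(C)(C)[Si](C)(C)OC[C@@]1(C)CCC(C)=C[C@H]1C#CO[Si](C(C)C)(C(C)C)C(C)C
A3 | alternative 1 | 3-methoxycyclobut-2-en-1-one | COC1=CC(=O)C1
A4 | alternative 2 | (6aS,10aS)-1,3,6-trimethoxy-6a,9-dimethyl-6a,7,8,10a-tetrahydro-6H-benzo[c]chromene (either C6 epimer) | COC1Oc2cc(OC)cc(OC)c2[C@@H]2C=C(C)CC[C@]12C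
A5 | alternative 2 | 3,5-dimethoxyphenol | COc1cc(O)cc(OC)c1
A6 | alternative 2 | (2Z)-7-methoxy-3,6-dimethylhepta-2,6-dienal (enol ether of either geometry) | O=C/C=C(C)\CCC(C)=COC
A7 | alternative 2 | 6-[(2Z)-7-methoxy-3,6-dimethylhepta-2,6-dien-1-ylidene]-3,5-dimethoxycyclohexa-2,4-dien-1-one | O=C1C=C(OC)C=C(OC)C1=C/C=C(C)\CCC(C)=COC
A8 | alternative 3 | (6aS,10aS)-1,3-dimethoxy-9-methyl-6-oxo-10-(trimethylsilyl)-7,10-dihydro-6H-benzo[c]chromene-6a(10aH)-carbaldehyde (either C10 epimer) | O=C[C@]12CC=C(C)C([Si](C)(C)C)[C@H]1c1c(OC)cc(OC)cc1OC2=O
A9 | alternative 3 | 5,7-dimethoxy-2-oxo-2H-chromene-3-carbaldehyde | COc1cc(OC)c2cc(C=O)c(=O)oc2c1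
A10 | alternative 3 | (E)-trimethyl(2-methylbuta-1,3-dien-1-yl)silane | C[Si](C)(C)/C=C(\C)C=C
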